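I have no rate constant for this flask, but the autumn readings give me an amount to use in its place. A solid substrate goes into solution and turns into intermediate and target.

| flask | solid substrate | remark | time |
|---|---|---|---|
| autumn | 10 mM | run made earlier |  |
| flask | 20 mM |  | 30 h |

autumn run (percent of the solid substrate charged)

| time / h | solid substrate / % | target / % | intermediate / % |
|---|---|---|---|
| 1.33 | 52.4 | 20.9 | 19.2 |
| 2.50 | 46.3 | 25.4 | 20.9 |
| 4.00 | 42.6 | 25.2 | 23.2 |
| 5.00 | 43.8 | 27.3 | 25.3 |
| 6.00 | 44.2 | 26.1 | 22.8 |

(standard deviation of a reading: 1 percentage point)

- as a solid, counted per litre of solution: solid substrate
- what was read earlier has a scatter of 1 percentage point, one standard deviation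
- at the start none of the solid substrate is in solution
- what has only dissolved of solid substrate counts as not reacted
- the reaction counts as stopped when no species that holds the solid substrate changes by six tenths of a point or more over the second half of the time

* at 30 h, what has stopped the reaction, if anything has (for what has run out or reacted, a solid counts together with what of it has only dissolved) (all of the solid substrate has reacted / forward and back rates have come level / it is still moving)
* part of the solid substrate that has turned into other species by 30 h (what has only dissolved does not count)
* the target standing at 30 h, as a percentage of the solid substrate charged
* the intermediate standing at 30 h, as a percentage of the solid substrate charged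

From 4.00 h on, the autumn run stands level within its scatter. There, intermediate and target together read 5.00 mM on average: this is the made stock, the amount held as those two once the autumn run stands level. I reckon with the fraction left, which is one minus made stock over charge.

Take the main step first, solid to products, one way: the fraction left heads for zero, yet the autumn run still shows 44.2% solid at 6.00 h. Add the way back, with everything dissolved: the percentages then carry over from the autumn run, and the fraction left stays 50.0%. Now add the solid itself. The autumn run stands level with 44.2% solid still read at 6.00 h, so the solid is no limiting reagent there, and I take what is dissolved to sit at its ceiling, as in a saturated solution. On that view the made stock carries over in mM, and extra charge stays as solid. In this flask the stock is less than the 20 mM charged, so I take a fraction left of 75.0%, with target 13.1% and intermediate 11.9%. The autumn readings stand level from 4.00 h, well before 30 h, so I expect forward and back rates to have come level in this flask.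

The forecast says forward and back rates have come level, with 28% converted (range 25% to 58%), 13.3% target and 12% intermediate: “Doubling the charge would then give the same mM”. Its conversion stands above my 25.0%.

In the flask, forward and back rates have come level, with 25.0% converted, 13.1% target and 11.9% intermediate, and 71.5% solid still lying at 30.0 h.

    solid substrate ⇌ starting material, rate k1*(cs1 - [starting material]) while solid is left; crystals form when [starting material] > cs1 (solubility = 0.700 mM, k = 0.0410 s⁻¹)
    intermediate ⇌ target (K = 1.10, k = 0.0260 s⁻¹)
    starting material ⇌ intermediate (K = 3.40, k = 0.00260 s⁻¹)

For a neighbouring flask with 12 mM charged, the made stock gives a fraction left of 58.3%. That neighbouring flask ends with 58% of its charge still there, solid or dissolved, and 41.6% converted.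

The data are calculated for substances that don't exist; noise was put on by code.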